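Compound numbers are those of the route and of the compound list at the end; atom numbers C1–C10 of the target skeleton are used for every intermediate.

## Analysis of the target

Target 36 is a bicyclo[3.2.1]octane in which a cyclohexanone ring (C1–C2–C3–C4–C5–C8) and a five-membered ring (C1–C7–C6–C5–C8) share the bridgeheads C1 and C5 and the bridging ketone C8. C1 carries the isobutyryl group (carbonyl C9), C2 is the CMe2 carbon, C3 and C5 carry prenyl groups, C6 is the tertiary carbinol with the side-chain carbonyl C10, and C7 is the ring ketone. There are four stereocentres (C1, C3, C5, C6). The bridge C6–C7 spans C1 and C5 on one face of the six-membered ring, the C3 prenyl group is equatorial with C3–H pointing towards that bridge, and at C6 the hydroxyl is endo (towards C2–C3–C4) while the acyl group is exo (towards C8). The sensitive groups are the non-enolisable triketone at C1 (C7, C8, C9; retro-Claisen with oxygen nucleophiles), the tertiary α-ketol at C6, which is also β-hydroxy to C8 (retro-aldol), the Z γ-hydroxy enone (isomerisation, hemiketal formation) and two prenyl groups. The hard point is C1: a carbon with three acyl groups next to CMe2, a bridgehead in the product and the unfavourable side of a Claisen equilibrium in any open precursor. The strategy rests on the chain C9–C1–C7–C6–carbonyl: the isobutyryl carbonyl and a carbonyl on C6 are 1,5-related through C1, C7 and C6. That is the pattern left when a cyclobutanol C1–C7–C6–C9 is opened by retro-aldol, which points to an enone–enol photocycloaddition.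

## Retrosynthetic reasoning

**Side chain (C13–CH3, then C6–C10).** In 36 the Z hydroxy enone is cut at one methyl–C13 bond, which leads to the cis-enedione 34 and requires a methyl addition that touches only the unhindered methyl ketone. 34 is an opened 2,5-disubstituted furan, so the five-carbon chain comes from 31 and is joined through C6–C10 to the C6 carbonyl of trione 30. The bond is cut there because a carbon nucleophile entering C6 from the exo face leaves oxygen endo and C10 exo, as in 36. Keeping a carboxyl carbon on C6 as C10 and adding oxygen electrophilically from the same face would give the C6 epimer. The tertiary oxygen is silylated (32, 35) so that the opened furan cannot close onto it.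

**C6 and C7 oxidation levels, prenyl groups.** Trione 30 is reduced to diketone 28 by removing the C6 carbonyl (acyloin 29 as the intermediate level). In 28 the C7 ketone is traced to a silyloxy group and the C6 hydrogen to a carboxyl group that leaves by decarboxylation once C7 is a ketone (27, 26, 25, 24). The two prenyl groups of 24 are cut at their double bonds (Wittig with 23) to dialdehyde 22 and bis-acetal 21, because no alkene other than the two reacting ones may be present in the photochemical step.

**Key disconnection (C6–C7 and C1–C9).** In 21 the bonds C6–C7 and C1–C9 are cut after a bond C6–C9 is added in thought. This gives the cyclobutane 20, the crossed [2+2] adduct of the enone C1=C7 and the enol ether C6=C9 of 19. The cut is made here because C1–C9 cannot be formed by polar chemistry (bridgehead enolate), whereas radical recombination followed by strain-releasing retro-aldol makes it irreversibly. The gain is the five-membered ring, the quaternary C1 with its acyl group and an oxygen on C7. The forward reaction must be crossed (secured by the two-atom tether C8–C5), must join two fully substituted carbons, and must fragment at C6–C9 only.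

**The arm on C5 (C6–C9, C5–C6) and C7 (C1–C7).** 19 is the silylated enol of β-keto ester 18, which is cut at C6–C9 (Claisen acylation of 16 with 17). 16 is the silyl ether of 15, which is cut at C5–C6 (alkylation of the dianion of 13 with 14). The acetal chain is put on C5 before the acetate arm so that the arm enters axially, trans to the C3 substituent. 13 is cut at C1–C7 (formylation of 12). The formyl group is the future C7 and also leaves C5 as the only site for the second deprotonation.

**Ring substituents.** 12 comes from 10 by ozonolysis and acetalisation (via 11). In 10 the two C2 methyl groups and the C5 allyl group are cut: conjugate methylation of 9, α′-allylation of enone 7 with 8, and conjugate methylation with re-dehydrogenation of 5 (via 6). Using the enone twice fixes the regiochemistry: α′-deprotonation places the allyl group at C5, and the second conjugate addition leaves C1 as a methylene.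

**Stereocentre C3.** 5 is opened at C1–C2 (aldol condensation via 4) to 3, and 3 is cut at C3–C4 into 1 and 2 (enamine-catalysed Michael addition). This is the only stereocentre not set by the substrate. A shorter chiral-pool entry that closes the ring by a thermal enol-ene reaction was set aside because it would place a second uncertain step before the key step.

## Alternatives that were turned down

**Alternative 1:** The bond C1–C2 is cut in the selenide A2, leading back to achiral cohulupone A1 with both prenyl groups on C5. In the forward step a chiral Lewis-base-bound selenium electrophile would form a seleniranium ion on one of the two enantiotopic prenyl alkenes, and the enol carbon C1 would open it at the tertiary carbon C2 (6-endo).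
- For: A1 is a few steps from simple materials and already holds the acyl group, the quaternary C5 and all ring carbonyls. One step would give the bicycle, C1, C5 and C3 at the oxidation level of 30 without protecting groups. On step economy this is clearly stronger than the chosen route.
- Against: the enol of a triketone is a weak carbon nucleophile, and its oxygen would be expected to attack the seleniranium ion instead, giving a cyclic enol ether. Carbon attack must join two fully substituted carbons. The catalyst at selenium is far from the prochiral C5. C3 then carries selenium and not carbon, and a C3 radical generated for allylation has a 5-exo path onto the C5 prenyl alkene.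
- Comparison: the chosen route is longer, but it sets C3 with its carbon substituent first by a dependable catalytic step, enforces the regiochemistry at C1 by a tether, and uses only known step types.

**Alternative 2:** The bonds C4–C5 and C3–allyl are cut in A4, leading back to the bromide A3, which carries a reverse-prenyl group on C1. In the forward step the C5 radical would add 6-endo to the terminal alkene carbon C4, and the C3 radical would be captured by an allyl-tin transfer reagent.
- For: the crowded C1–C2 bond would come from a sigmatropic shift, which tolerates congestion. The trione ring is present from the start, and ring and C3–C bond form in one operation. It is shorter than the chosen route.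
- Against: the two radicals make opposite demands. The electrophilic diacyl radical at C5 is trapped quickly by the electron-rich allyl donor before it cyclises, whereas the nucleophilic C3 radical needs a high concentration of that same mismatched trap. The C3 configuration would rest on the face selectivity of a radical capture, and the absolute configuration of C1 on an asymmetric rearrangement of a fully substituted enol.
- Comparison: the chosen route gives up the shorter sequence for substrate-controlled configuration at C5 and C1 and a catalyst-controlled C3.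

**Alternative 3:** The bond C1–C7 is cut in A6, leading back to the β-diketone A5 with an axial α-silyloxy ester arm on C5. In the forward step the C1 enolate would attack the ester carbon (5-exo), and the product would be held as its C6 enolate.
- For: it is polar and scalable, the prenyl groups need no masking, C6 is already oxygenated, and C7 arrives as a ketone. It therefore avoids both the acetal detour and the free C7 carbinol of the chosen route, and on these points it is stronger.
- Against: the closure forms a non-enolisable triacyl carbon, which is the unfavourable side of a Claisen equilibrium. The starting enolate is stabilised by two carbonyls and the product enolate by one, so the expelled alkoxide should reopen the ring. O-acylation to an enol lactone is the easier kinetic path at the hindered C1.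
- Comparison: the chosen photochemical step makes the same quaternary centre without an equilibrium to overcome.

Key step: step 12

Remarks on the chemistry:
- The Z γ-hydroxy enone of 36 may equilibrate with its five-membered cyclic hemiketal; the open form is taken as the target.
- The sense of induction in step 1 is assumed to follow the usual model for diarylprolinol silyl ether enamines; the R catalyst would be used if the product proved antipodal.
- Labile centres (C5 before step 8; C6 and C7 between steps 12 and 19) are drawn as one epimer or left open; all epimers converge.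

## Route

Step 1
Reactants: 1 pent-4-enal, 2 but-3-en-2-one
Product: 3 (S)-2-allyl-5-oxohexanal
Conditions: (S)-2-[diphenyl(trimethylsilyloxy)methyl]pyrrolidine (5 mol %), ethyl 3,4-dihydroxybenzoate (20 mol %), neat, 4 °C
Reagents that add atoms: none
Why: Enamine-catalysed Michael addition of an aldehyde to an enone; the diarylsilyloxymethyl group shields one face of the anti-enamine, so the enone is attacked on the open face and C3 is set, the only stereocentre of the route that is not substrate-controlled.

Step 2
Reactants: 3
Product: 5 (S)-4-allylcyclohex-2-en-1-one, via ketol 4 (not isolated)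
Conditions: LiOH (cat.), iPrOH, rt
Reagents that add atoms: none
Why: Intramolecular aldol condensation of the methyl ketone onto the aldehyde closes the six-membered ring (bond C1–C2); mild hydroxide in isopropanol should dehydrate the ketol without epimerising the γ-stereocentre C3.

Step 3
Reactants: 5
Product: 7 (S)-4-allyl-3-methylcyclohex-2-en-1-one, via selenide 6 (not isolated)
Conditions: Me2CuLi (from MeLi, CuI), Et2O, −78 → −20 °C; PhSeBr, THF, −78 °C; then H2O2, pyridine, CH2Cl2, 0 °C
Reagents that add atoms: methyllithium (delivered as Me2CuLi), [Li]C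
Why: Cuprate conjugate addition at C2 anti to the C3 allyl group, selenenylation of the regiodefined enolate at C1 and selenoxide syn-elimination towards the only β-hydrogen (C2–H) return the enone with the first C2 methyl group; palladium-based dehydrogenation is avoided because the silyl enol ether could cyclise onto the allyl group.

Step 4
Reactants: 7, 8 allyl bromide
Product: 9 4,6-diallyl-3-methylcyclohex-2-en-1-one (C4 as in 7; C6 epimers)
Conditions: LiN(iPr)2, THF, −78 °C; then 8, −78 → 0 °C
Reagents that add atoms: none
Why: Kinetic deprotonation of a cyclohexenone takes place at the α′ carbon (C5), so the allyl group is placed regiospecifically on the side remote from C2; the C5 configuration does not matter because C5 is enolised again in step 8.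

Step 5
Reactants: 9
Product: 10 2,4-diallyl-5,5-dimethylcyclohexan-1-one (C4 unchanged; C2 epimers)
Conditions: Me2CuLi (from MeLi, CuI), Et2O, −20 → 0 °C
Reagents that add atoms: methyllithium (delivered as Me2CuLi), [Li]C
Why: A second cuprate conjugate addition to the β-methyl enone creates the gem-dimethyl carbon C2 (no new stereocentre) and leaves C1 as a methylene.

Step 6
Reactants: 10
Product: 12 2,4-bis(2,2-dimethoxyethyl)-5,5-dimethylcyclohexan-1-one (4S; C2 epimers), via dialdehyde 11 (not isolated)
Conditions: O3, CH2Cl2/MeOH, −78 °C; Me2S; then HC(OMe)3, TsOH (cat.), MeOH, 0 °C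
Reagents that add atoms: methanol, CO; trimethyl orthoformate, COC(OC)OC
Why: Ozonolysis of both terminal alkenes and acid-catalysed acetalisation of the two aldehydes; with a stoichiometric amount of orthoformate the hindered ring ketone should stay free. Both future prenyl groups are now masked in a form that does not react with an excited enone.

Step 7
Reactants: 12
Product: 13 (Z)-4,6-bis(2,2-dimethoxyethyl)-2-(hydroxymethylene)-3,3-dimethylcyclohexan-1-one (C6 epimers)
Conditions: NaH, HCO2Et, EtOH (cat.), THF, 0 °C → rt; AcOH
Reagents that add atoms: ethyl formate, CCOC=O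
Why: Claisen formylation under equilibrating conditions; only reaction at the C1 methylene gives an enolisable β-keto aldehyde (the stable sodium enolate), so the formyl carbon C7 should end at C1 despite the neighbouring quaternary C2, while formylation at the C5 methine is reversible.

Step 8
Reactants: 13, 14 methyl bromoacetate
Product: 15 methyl 2-[1,5-bis(2,2-dimethoxyethyl)-3-(hydroxymethylene)-4,4-dimethyl-2-oxocyclohexyl]acetate (acetate arm trans to the C3 side chain; the two acetal chains cis)
Conditions: LiN(iPr)2 (2.3 equiv), THF, −78 → 0 °C; then 14, −78 °C; AcOH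
Reagents that add atoms: none
Why: Dianion alkylation of a 2-hydroxymethylene ketone; the second deprotonation can only occur at C5 and the more basic α′ site reacts. Axial attack on the C5 enolate, on the side of the axial C3–H and away from the equatorial C3 side chain, should set the quaternary centre with the arm trans to the C3 substituent.

Step 9
Reactants: 15
Product: 16 methyl 2-[(3Z)-3-[(tert-butyldimethylsilyloxy)methylene]-1,5-bis(2,2-dimethoxyethyl)-4,4-dimethyl-2-oxocyclohexyl]acetate
Conditions: tBuMe2SiCl, Et3N, 4-(dimethylamino)pyridine (cat.), CH2Cl2, 0 °C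
Reagents that add atoms: tert-butyldimethylsilyl chloride, CC(C)(C)[Si](C)(C)Cl
Why: O-silylation of the enolised β-keto aldehyde gives the photoactive vinylogous silyl ester; the Z isomer (silyloxy syn to C8=O) is expected because the E isomer would press the silyloxy group against CMe2.

Step 10
Reactants: 16, 17 isobutyryl chloride
Product: 18 methyl 2-[(3Z)-3-[(tert-butyldimethylsilyloxy)methylene]-1,5-bis(2,2-dimethoxyethyl)-4,4-dimethyl-2-oxocyclohexyl]-4-methyl-3-oxopentanoate (C6 epimers)
Conditions: LiN(iPr)2 (2.2 equiv), THF, −78 °C; then 17; AcOH, −78 °C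
Reagents that add atoms: none
Why: Crossed Claisen acylation of the ester enolate, the only acidic site now that C8 has no α-hydrogen; the second equivalent of base stores the product as its enolate. Conjugate addition of the enolate to C7 would be a 5-endo closure to a bridgehead enolate and should not compete.

Step 11
Reactants: 18
Product: 19 trimethylsilyl enol ether of 18 at C9 (E/Z mixture at C6=C9)
Conditions: KN(SiMe3)2, THF, −78 °C; Me3SiCl; pentane, filtration
Reagents that add atoms: chlorotrimethylsilane, C[Si](C)(C)Cl
Why: O-silylation of the potassium enolate holds the arm entirely in the enol form needed as the alkene partner, since the hindered β-keto ester itself is little enolised; the enol ether geometry is irrelevant because C9 becomes a carbonyl again.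

Step 12
Reactants: 19
Product: 21 methyl 7-(tert-butyldimethylsilyloxy)-3,5-bis(2,2-dimethoxyethyl)-2,2-dimethyl-1-(2-methylpropanoyl)-8-oxobicyclo[3.2.1]octane-6-carboxylate (drawn 6-exo ester and 7-exo silyloxy), via photoadduct 20 (not isolated)
Conditions: hν (350 nm lamps, filter cutting off below 330 nm), degassed MeCN, 5 mM, 10 °C; then Bu4NF, AcOH, THF, 0 °C
Reagents that add atoms: none
Why: Excitation of the vinylogous silyl ester gives the twisted enone triplet, whose β-carbon C7 bonds to C6 of the silyl enol ether (1,5-closure by the rule of five; 5-exo with respect to C6=C9), closing the ring C1–C7–C6–C5–C8. The 1,4-biradical (C1 α-keto, C9 α-silyloxy) then collapses to the crossed cyclobutane 20, a bicyclo[2.1.1]hexan-2-one; the closest known reaction type is the crossed intramolecular [2+2] photocycloaddition of 1,5-hexadien-3-ones combined with the de Mayo enone–enol sequence. The two-atom tether C8–C5 allows only the crossed mode, so C9 must end on C1, and a biradical with C9 on the endo side cannot close and should revert to 19. Buffered fluoride frees the C9 cyclobutanol, and retro-aldol cleavage breaks C6–C9 towards the ester enolate with release of ring strain, whereas cleavage of C1–C9 would need a bridgehead enolate. C1 is set by the substrate: the two-carbon bridge can only span C1 and C5 on the face of the axial arm fixed in step 8. C7 (first bond) and C6 (enolate protonation) are not controlled and need not be, because both become trigonal in steps 17–19. The step needs cycloaddition to outrun hydrogen abstraction from the acetal C–H bonds and must not photolyse the product ketones; the short tether, high dilution and the long-wavelength filter are meant to secure this.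

Step 13
Reactants: 21
Product: 22 methyl 7-(tert-butyldimethylsilyloxy)-2,2-dimethyl-1-(2-methylpropanoyl)-8-oxo-3,5-bis(2-oxoethyl)bicyclo[3.2.1]octane-6-carboxylate
Conditions: pyridinium p-toluenesulfonate, acetone/H2O, 50 °C
Reagents that add atoms: water, O
Why: Mild acid-catalysed acetal hydrolysis; the hindered secondary silyl ether and the methyl ester should be stable. The dialdehyde is used at once to avoid aldol reaction between the two chains.

Step 14
Reactants: 22, 23 isopropyltriphenylphosphonium iodide
Product: 24 methyl 7-(tert-butyldimethylsilyloxy)-2,2-dimethyl-3,5-bis(3-methylbut-2-enyl)-1-(2-methylpropanoyl)-8-oxobicyclo[3.2.1]octane-6-carboxylate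
Conditions: 23, n-BuLi, THF, 0 °C; then 22, −78 → 0 °C
Reagents that add atoms: none
Why: Double Wittig olefination with the non-stabilised isopropylidene ylide; the aldehydes react at low temperature, the C8 and C9 ketones are each flanked by a quaternary carbon, and the ester is inert.

Step 15
Reactants: 24
Product: 25 the corresponding bicyclo[3.2.1]octane-6-carboxylic acid
Conditions: LiSPr (from n-PrSH, n-BuLi), HMPA, rt; then 1 M HCl
Reagents that add atoms: none
Why: SN2 demethylation at the ester methyl by thiolate is insensitive to the crowding at the carboxyl carbon, where hydroxide saponification would be slow and could eliminate the β-silyloxy group.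

Step 16
Reactants: 25
Product: 26 7-hydroxy-2,2-dimethyl-3,5-bis(3-methylbut-2-enyl)-1-(2-methylpropanoyl)-8-oxobicyclo[3.2.1]octane-6-carboxylic acid
Conditions: HF·pyridine, THF, 0 °C
Reagents that add atoms: none
Why: Cleavage of the hindered secondary silyl ether under acidic, non-basic conditions; base is excluded because the C7 carbinol is the aldol of a 1,3-diketone and would open by retro-aldol. The crude product is oxidised at once.

Step 17
Reactants: 26
Product: 28 2,2-dimethyl-3,5-bis(3-methylbut-2-enyl)-1-(2-methylpropanoyl)bicyclo[3.2.1]octane-7,8-dione, via keto acid 27 (not isolated)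
Conditions: Dess–Martin periodinane, pyridine, CH2Cl2, 0 °C → rt; then 40 °C
Reagents that add atoms: none
Why: Periodinane oxidation of the secondary alcohol gives a β-keto acid, which should lose CO2 through the ordinary (non-bridgehead) enol C6=C7; the carboxyl carbon is thus removed without nucleophiles near the now complete triketone at C1.

Step 18
Reactants: 28
Product: 29 6-hydroxy-2,2-dimethyl-3,5-bis(3-methylbut-2-enyl)-1-(2-methylpropanoyl)bicyclo[3.2.1]octane-7,8-dione (drawn 6-exo OH)
Conditions: LiN(SiMe3)2, THF, −78 °C; 2-(phenylsulfonyl)-3-phenyloxaziridine; AcOH, −78 °C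
Reagents that add atoms: 2-(phenylsulfonyl)-3-phenyloxaziridine, O=S(=O)(c1ccccc1)N1OC1c1ccccc1
Why: C6 is the only methylene α to a ketone, so the amide base should give the C6=C7 enolate in preference to the hindered isopropyl methine; electrophilic hydroxylation by the oxaziridine gives the acyloin, whose configuration is lost in step 19. The cold acidic quench prevents retro-aldol of the alkoxide.

Step 19
Reactants: 29
Product: 30 2,2-dimethyl-3,5-bis(3-methylbut-2-enyl)-1-(2-methylpropanoyl)bicyclo[3.2.1]octane-6,7,8-trione
Conditions: Dess–Martin periodinane, CH2Cl2, rt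
Reagents that add atoms: none
Why: Non-basic oxidation of the acyloin to the vicinal dione; direct SeO2 oxidation of 28 is not used because it would attack the prenyl groups.

Step 20
Reactants: 30, 31 2-methylfuran
Product: 32 6-(5-methylfuran-2-yl)-2,2-dimethyl-3,5-bis(3-methylbut-2-enyl)-1-(2-methylpropanoyl)-6-(trimethylsilyloxy)bicyclo[3.2.1]octane-7,8-dione (furyl exo; silyloxy endo)
Conditions: 31, n-BuLi, THF, 0 °C; then 30, THF, −78 °C; Me3SiCl, −78 → −20 °C
Reagents that add atoms: chlorotrimethylsilane, C[Si](C)(C)Cl
Why: 1,2-Addition of the furyllithium to the more accessible carbonyl of the dione: C6 is flanked by C5 with its CH2 substituent, whereas C7 lies next to C1 with the isobutyryl group and CMe2. Attack from the exo face (side of C8) is expected because the endo face is covered by the C2–C3–C4 bridge with its axial C3–H, placing furyl exo and oxygen endo as in 36; silylation in the same flask blocks retro-aldol and later hemiketal formation.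

Step 21
Reactants: 32
Product: 34 2,2-dimethyl-3,5-bis(3-methylbut-2-enyl)-1-(2-methylpropanoyl)-6-[(Z)-4-oxopent-2-enoyl]-6-(trimethylsilyloxy)bicyclo[3.2.1]octane-7,8-dione, via endoperoxide 33 (not isolated)
Conditions: O2, methylene blue, visible light, CH2Cl2, −78 °C; then Me2S, −78 °C → rt
Reagents that add atoms: oxygen, O=O
Why: [4+2] cycloaddition of singlet oxygen to the electron-rich 2,5-disubstituted furan is much faster than the ene reaction of trisubstituted alkenes; reduction of the endoperoxide opens it to the cis-enedione, whose Z geometry comes from the ring. The silyl ether prevents closure to a pyranone hemiketal.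

Step 22
Reactants: 34
Product: 35 6-[(Z)-4-hydroxy-4-methylpent-2-enoyl]-2,2-dimethyl-3,5-bis(3-methylbut-2-enyl)-1-(2-methylpropanoyl)-6-(trimethylsilyloxy)bicyclo[3.2.1]octane-7,8-dione
Conditions: MeTi(OiPr)3 (from MeLi, ClTi(OiPr)3), Et2O, −30 → 0 °C
Reagents that add atoms: methyltitanium triisopropoxide, C[Ti](OC(C)C)(OC(C)C)OC(C)C
Why: The titanium reagent adds only in 1,2-fashion and is very sensitive to hindrance; the methyl ketone is the one carbonyl not attached to a quaternary carbon (C7, C8, C9 and C10 all are), and the reagent is not basic enough for retro-Claisen cleavage.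

Step 23
Reactants: 35
Product: 36 6-hydroxy-6-[(Z)-4-hydroxy-4-methylpent-2-enoyl]-2,2-dimethyl-3,5-bis(3-methylbut-2-enyl)-1-(2-methylpropanoyl)bicyclo[3.2.1]octane-7,8-dione (target)
Conditions: HF·pyridine, pyridine, THF, 0 °C
Reagents that add atoms: none
Why: Buffered acidic fluoride removes the tertiary trimethylsilyl ether without base, so the triketone, the α-ketol and the Z hydroxy enone should survive.

## Compound list

1 | pent-4-enal | C=CCCC=O | starting material
2 | but-3-en-2-one | CC(=O)C=C | starting material
3 | (S)-2-allyl-5-oxohexanal | C=CC[C@@H](C=O)CCC(C)=O | intermediate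
4 | (4S)-4-allyl-3-hydroxycyclohexan-1-one (ketol) | C=CC[C@@H]1CCC(=O)CC1O | intermediate (not isolated)
5 | (S)-4-allylcyclohex-2-en-1-one | C=CC[C@@H]1CCC(=O)C=C1 | intermediate
6 | 3,4-trans-4-allyl-3-methyl-2-(phenylselanyl)cyclohexan-1-one | C=CC[C@@H]1CCC(=O)C([Se]c2ccccc2)[C@H]1C | intermediate (not isolated)
7 | (S)-4-allyl-3-methylcyclohex-2-en-1-one | C=CC[C@@H]1CCC(=O)C=C1C | intermediate
8 | allyl bromide | C=CCBr | starting material
9 | 4,6-diallyl-3-methylcyclohex-2-en-1-one (C6 epimers) | C=CC[C@@H]1CC(CC=C)C(=O)C=C1C | intermediate
10 | 2,4-diallyl-5,5-dimethylcyclohexan-1-one (C2 epimers) | C=CC[C@@H]1CC(CC=C)C(=O)CC1(C)C | intermediate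
11 | 2,2'-(4,4-dimethyl-6-oxocyclohexane-1,3-diyl)diacetaldehyde | O=CC[C@@H]1CC(CC=O)C(=O)CC1(C)C | intermediate (not isolated)
12 | (4S)-2,4-bis(2,2-dimethoxyethyl)-5,5-dimethylcyclohexan-1-one (C2 epimers) | COC(OC)C[C@@H]1CC(CC(OC)OC)C(=O)CC1(C)C | intermediate
13 | (Z)-4,6-bis(2,2-dimethoxyethyl)-2-(hydroxymethylene)-3,3-dimethylcyclohexan-1-one | COC(OC)C[C@@H]1CC(CC(OC)OC)C(=O)/C(=C\O)C1(C)C | intermediate
14 | methyl bromoacetate | COC(=O)CBr | starting material
15 | methyl 2-[1,5-bis(2,2-dimethoxyethyl)-3-(hydroxymethylene)-4,4-dimethyl-2-oxocyclohexyl]acetate | COC(OC)C[C@@H]1C[C@](CC(=O)OC)(CC(OC)OC)C(=O)/C(=C\O)C1(C)C | intermediate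
16 | tert-butyldimethylsilyl enol ether of 15 | COC(OC)C[C@@H]1C[C@](CC(=O)OC)(CC(OC)OC)C(=O)/C(=C\O[Si](C)(C)C(C)(C)C)C1(C)C | intermediate
17 | isobutyryl chloride | CC(C)C(=O)Cl | starting material
18 | β-keto ester: methyl 2-[3-(silyloxymethylene)-1,5-bis(2,2-dimethoxyethyl)-4,4-dimethyl-2-oxocyclohexyl]-4-methyl-3-oxopentanoate | COC(OC)C[C@@H]1C[C@]([C@@H](C(=O)OC)C(=O)C(C)C)(CC(OC)OC)C(=O)/C(=C\O[Si](C)(C)C(C)(C)C)C1(C)C | intermediate
19 | trimethylsilyl enol ether of 18 | COC(OC)C[C@@H]1C[C@](C(C(=O)OC)=C(O[Si](C)(C)C)C(C)C)(CC(OC)OC)C(=O)/C(=C\O[Si](C)(C)C(C)(C)C)C1(C)C | intermediate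
20 | crossed photoadduct (bicyclo[2.1.1]hexan-2-one cage with C7 and C9 silyl ethers; C9 epimers) | COC(OC)C[C@@H]1C[C@]2(CC(OC)OC)C(=O)[C@@]3([C@@H](O[Si](C)(C)C(C)(C)C)[C@@]2(C(=O)OC)C3(O[Si](C)(C)C)C(C)C)C1(C)C | intermediate (not isolated)
21 | methyl 7-(tert-butyldimethylsilyloxy)-3,5-bis(2,2-dimethoxyethyl)-2,2-dimethyl-1-(2-methylpropanoyl)-8-oxobicyclo[3.2.1]octane-6-carboxylate | COC(OC)C[C@@H]1C[C@]2(CC(OC)OC)C(=O)[C@@](C(=O)C(C)C)([C@@H](O[Si](C)(C)C(C)(C)C)[C@H]2C(=O)OC)C1(C)C | intermediate
22 | 3,5-bis(2-oxoethyl) dialdehyde from 21 | O=CC[C@@H]1C[C@]2(CC=O)C(=O)[C@@](C(=O)C(C)C)([C@@H](O[Si](C)(C)C(C)(C)C)[C@H]2C(=O)OC)C1(C)C | intermediate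
23 | isopropyltriphenylphosphonium iodide | CC(C)[P+](c1ccccc1)(c1ccccc1)c1ccccc1.[I-] | starting material
24 | 3,5-diprenyl 7-silyloxy methyl ester | CC(C)=CC[C@@H]1C[C@]2(CC=C(C)C)C(=O)[C@@](C(=O)C(C)C)([C@@H](O[Si](C)(C)C(C)(C)C)[C@H]2C(=O)OC)C1(C)C | intermediate
25 | 3,5-diprenyl 7-silyloxy carboxylic acid | CC(C)=CC[C@@H]1C[C@]2(CC=C(C)C)C(=O)[C@@](C(=O)C(C)C)([C@@H](O[Si](C)(C)C(C)(C)C)[C@H]2C(=O)O)C1(C)C | intermediate
26 | 7-hydroxy carboxylic acid | CC(C)=CC[C@@H]1C[C@]2(CC=C(C)C)C(=O)[C@@](C(=O)C(C)C)([C@@H](O)[C@H]2C(=O)O)C1(C)C | intermediate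
27 | 7-oxo carboxylic acid | CC(C)=CC[C@@H]1C[C@]2(CC=C(C)C)C(=O)[C@@](C(=O)C(C)C)(C(=O)[C@H]2C(=O)O)C1(C)C | intermediate (not isolated)
28 | 2,2-dimethyl-3,5-bis(3-methylbut-2-enyl)-1-(2-methylpropanoyl)bicyclo[3.2.1]octane-7,8-dione | CC(C)=CC[C@@H]1C[C@]2(CC=C(C)C)C(=O)[C@@](C(=O)C(C)C)(C(=O)C2)C1(C)C | intermediate
29 | 6-hydroxy derivative of 28 (acyloin) | CC(C)=CC[C@@H]1C[C@]2(CC=C(C)C)C(=O)[C@@](C(=O)C(C)C)(C(=O)[C@H]2O)C1(C)C | intermediate
30 | 2,2-dimethyl-3,5-bis(3-methylbut-2-enyl)-1-(2-methylpropanoyl)bicyclo[3.2.1]octane-6,7,8-trione | CC(C)=CC[C@@H]1C[C@]2(CC=C(C)C)C(=O)[C@@](C(=O)C(C)C)(C(=O)C2=O)C1(C)C | intermediate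
31 | 2-methylfuran | Cc1ccco1 | starting material
32 | 6-exo-(5-methylfuran-2-yl)-6-endo-(trimethylsilyloxy)-7,8-dione | CC(C)=CC[C@@H]1C[C@]2(CC=C(C)C)C(=O)[C@@](C(=O)C(C)C)(C(=O)[C@@]2(O[Si](C)(C)C)c3ccc(C)o3)C1(C)C | intermediate
33 | furan endoperoxide of 32 | CC(C)=CC[C@@H]1C[C@]2(CC=C(C)C)C(=O)[C@@](C(=O)C(C)C)(C(=O)[C@@]2(O[Si](C)(C)C)C34OOC(C)(O3)C=C4)C1(C)C | intermediate (not isolated)
34 | 6-[(Z)-4-oxopent-2-enoyl]-6-(trimethylsilyloxy)-7,8-dione | CC(C)=CC[C@@H]1C[C@]2(CC=C(C)C)C(=O)[C@@](C(=O)C(C)C)(C(=O)[C@@]2(O[Si](C)(C)C)C(=O)/C=C\C(C)=O)C1(C)C | intermediate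
35 | 6-[(Z)-4-hydroxy-4-methylpent-2-enoyl]-6-(trimethylsilyloxy)-7,8-dione | CC(C)=CC[C@@H]1C[C@]2(CC=C(C)C)C(=O)[C@@](C(=O)C(C)C)(C(=O)[C@@]2(O[Si](C)(C)C)C(=O)/C=C\C(C)(C)O)C1(C)C | intermediate
36 | CNP0190794.1 | CC(C)=CC[C@@H]1C[C@]2(CC=C(C)C)C(=O)[C@@](C(=O)C(C)C)(C(=O)[C@@]2(O)C(=O)/C=C\C(C)(C)O)C1(C)C | target

Total step count: 23. Longest linear sequence: 23 steps (1 to 36).

## Least certain steps

**Step 12 (key step).** After the first bond the 1,4-biradical has to join two fully substituted carbons (C1 and C9); it may instead revert or disproportionate. The triplet may also abstract hydrogen from an acetal C–H bond, and prolonged irradiation may cleave the product ketones. The fallback lowers the steric load at C9. It sets out from 16, which is acylated with acetylimidazole instead of 17 to give the acetoacetate analogue F1. This is silylated to the enol ether F2 and irradiated to the cage F3, and buffered fluoride then gives the 1-acetyl bicycle F4. Two successive kinetic enolate methylations of the methyl ketone (LiN(iPr)2, MeI), through the 1-propanoyl compound F5, build the isopropyl ketone and return to 21.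

**Step 8.** The second deprotonation at the tertiary C5 may be slow, the hydroxymethylene oxygen may be alkylated instead, and the facial selectivity of the quaternisation may be incomplete. The fallback quaternises C5 before C7 is introduced. It sets out from 12, which under equilibrating silylation (Me3SiCl, Et3N, DMF, heat) gives the more substituted silyl enol ether F6. MeLi frees the lithium enolate, and 14 gives the keto ester F7. Kinetic deprotonation at C1 (LiN(iPr)2, −78 °C) and formylation with 2,2,2-trifluoroethyl formate return to 15.

**Step 16.** Once the silyl group is off, the C7 carbinol is the aldol adduct of a 1,3-diketone, and ring opening by retro-aldol (or a carbon-to-oxygen acyl shift) may occur before oxidation. The fallback oxidises C7 before the retro-aldol, while C9 is still a protected carbinol and C1 a cage bridgehead, so that the diketone-stabilised leaving group does not yet exist. It sets out from 18, which is converted (KN(SiMe3)2, iPr3SiOTf) into the triisopropylsilyl enol ether F8 and irradiated to the cage F9, which is kept. HF·pyridine removes only the less shielded secondary silyl group to give the cage alcohol F10, and Dess–Martin periodinane gives the cage ketone F11. Bu4NF then opens the cage to the β-keto ester F12. Acetal hydrolysis to the dialdehyde F13, Wittig olefination to the diprenyl β-keto ester F14 and Krapcho dealkoxycarbonylation (LiCl, wet DMSO, heat) return to 28.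

**Step 20.** The organolithium may add to C7 instead of C6 or add twice, and the alkoxide may fragment by retro-aldol before it is silylated. The later furan opening and methyl addition also depend on chemoselectivity in the presence of the prenyl groups and four ketones. The fallback brings C10 in as an electrophile on the C6 enolate, again from the exo face, and so replaces steps 20 to 23. It sets out from 29, which is silylated (Et3SiOTf, 2,6-lutidine) to the triethylsilyl ether F15. Its enolate (LiN(SiMe3)2, −78 °C) is added to 4-methyl-4-(triethylsilyloxy)pent-2-ynal F16 to give the aldol F17. Dess–Martin oxidation gives the ynone F18, semi-hydrogenation (H2, Pd/CaCO3 poisoned with Pb(OAc)2, quinoline) gives the Z enone F19, and HF·pyridine removes both silyl groups to reach 36.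

## Further compounds

F1 | step 12 | acetoacetate analogue of 18 | COC(OC)C[C@@H]1C[C@](C(C(=O)OC)C(C)=O)(CC(OC)OC)C(=O)/C(=C\O[Si](C)(C)C(C)(C)C)C1(C)C
F2 | step 12 | trimethylsilyl enol ether of F1 | COC(OC)C[C@@H]1C[C@](C(C(=O)OC)=C(C)O[Si](C)(C)C)(CC(OC)OC)C(=O)/C(=C\O[Si](C)(C)C(C)(C)C)C1(C)C
F3 | step 12 | crossed photoadduct of F2 | COC(OC)C[C@@H]1C[C@]2(CC(OC)OC)C(=O)[C@@]3([C@@H](O[Si](C)(C)C(C)(C)C)[C@@]2(C(=O)OC)C3(C)O[Si](C)(C)C)C1(C)C
F4 | step 12 | 1-acetyl analogue of 21 | COC(OC)C[C@@H]1C[C@]2(CC(OC)OC)C(=O)[C@@](C(C)=O)([C@@H](O[Si](C)(C)C(C)(C)C)[C@H]2C(=O)OC)C1(C)C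
F5 | step 12 | 1-propanoyl analogue of 21 | COC(OC)C[C@@H]1C[C@]2(CC(OC)OC)C(=O)[C@@](C(=O)CC)([C@@H](O[Si](C)(C)C(C)(C)C)[C@H]2C(=O)OC)C1(C)C
F6 | step 8 | trimethylsilyl enol ether of 12 (C5=C8) | COC(OC)C[C@@H]1CC(CC(OC)OC)=C(O[Si](C)(C)C)CC1(C)C
F7 | step 8 | methyl 2-[1,5-bis(2,2-dimethoxyethyl)-4,4-dimethyl-2-oxocyclohexyl]acetate | COC(OC)C[C@@H]1C[C@](CC(=O)OC)(CC(OC)OC)C(=O)CC1(C)C
F8 | step 16 | triisopropylsilyl enol ether of 18 | COC(OC)C[C@@H]1C[C@](C(C(=O)OC)=C(O[Si](C(C)C)(C(C)C)C(C)C)C(C)C)(CC(OC)OC)C(=O)/C(=C\O[Si](C)(C)C(C)(C)C)C1(C)C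
F9 | step 16 | crossed photoadduct of F8 | COC(OC)C[C@@H]1C[C@]2(CC(OC)OC)C(=O)[C@@]3([C@@H](O[Si](C)(C)C(C)(C)C)[C@@]2(C(=O)OC)C3(O[Si](C(C)C)(C(C)C)C(C)C)C(C)C)C1(C)C
F10 | step 16 | cage C7 alcohol | COC(OC)C[C@@H]1C[C@]2(CC(OC)OC)C(=O)[C@@]3([C@@H](O)[C@@]2(C(=O)OC)C3(O[Si](C(C)C)(C(C)C)C(C)C)C(C)C)C1(C)C
F11 | step 16 | cage C7 ketone | COC(OC)C[C@@H]1C[C@]2(CC(OC)OC)C(=O)[C@@]3(C(=O)[C@@]2(C(=O)OC)C3(O[Si](C(C)C)(C(C)C)C(C)C)C(C)C)C1(C)C
F12 | step 16 | methyl 3,5-bis(2,2-dimethoxyethyl)-2,2-dimethyl-1-(2-methylpropanoyl)-7,8-dioxobicyclo[3.2.1]octane-6-carboxylate | COC(OC)C[C@@H]1C[C@]2(CC(OC)OC)C(=O)[C@@](C(=O)C(C)C)(C(=O)C2C(=O)OC)C1(C)C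
F13 | step 16 | 3,5-bis(2-oxoethyl) dialdehyde from F12 | O=CC[C@@H]1C[C@]2(CC=O)C(=O)[C@@](C(=O)C(C)C)(C(=O)C2C(=O)OC)C1(C)C
F14 | step 16 | 3,5-diprenyl β-keto ester | CC(C)=CC[C@@H]1C[C@]2(CC=C(C)C)C(=O)[C@@](C(=O)C(C)C)(C(=O)C2C(=O)OC)C1(C)C
F15 | step 20 | triethylsilyl ether of 29 | CC(C)=CC[C@@H]1C[C@]2(CC=C(C)C)C(=O)[C@@](C(=O)C(C)C)(C(=O)[C@H]2O[Si](CC)(CC)CC)C1(C)C
F16 | step 20 | 4-methyl-4-(triethylsilyloxy)pent-2-ynal | O=CC#CC(C)(C)O[Si](CC)(CC)CC
F17 | step 20 | aldol adduct of F15 and F16 | CC(C)=CC[C@@H]1C[C@]2(CC=C(C)C)C(=O)[C@@](C(=O)C(C)C)(C(=O)[C@@]2(O[Si](CC)(CC)CC)C(O)C#CC(C)(C)O[Si](CC)(CC)CC)C1(C)C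
F18 | step 20 | ynone from F17 | CC(C)=CC[C@@H]1C[C@]2(CC=C(C)C)C(=O)[C@@](C(=O)C(C)C)(C(=O)[C@@]2(O[Si](CC)(CC)CC)C(=O)C#CC(C)(C)O[Si](CC)(CC)CC)C1(C)C
F19 | step 20 | bis(triethylsilyl) ether of 36 | CC(C)=CC[C@@H]1C[C@]2(CC=C(C)C)C(=O)[C@@](C(=O)C(C)C)(C(=O)[C@@]2(O[Si](CC)(CC)CC)C(=O)/C=C\C(C)(C)O[Si](CC)(CC)CC)C1(C)C
A1 | alternative 1 | cohulupone (enol form) | CC(C)C(O)=C1C(=O)C(=O)C(CC=C(C)C)(CC=C(C)C)C1=O
A2 | alternative 1 | 1-isobutyryl-2,2-dimethyl-3-(phenylselanyl)-5-prenylbicyclo[3.2.1]octane-6,7,8-trione | c3ccccc3[Se][C@@H]1C[C@]2(CC=C(C)C)C(=O)[C@@](C(=O)C(C)C)(C(=O)C2=O)C1(C)C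
A3 | alternative 2 | 4-bromo-2-isobutyryl-2-(2-methylbut-3-en-2-yl)-4-prenylcyclopentane-1,3,5-trione | BrC2(CC=C(C)C)C(=O)[C@@](C(=O)C(C)C)(C(=O)C2=O)C(C)(C)C=C
A4 | alternative 2 | 3-allyl-1-isobutyryl-2,2-dimethyl-5-prenylbicyclo[3.2.1]octane-6,7,8-trione | C=CC[C@@H]1C[C@]2(CC=C(C)C)C(=O)[C@@](C(=O)C(C)C)(C(=O)C2=O)C1(C)C
A5 | alternative 3 | methyl 2-[3-isobutyryl-4,4-dimethyl-2-oxo-1,5-diprenylcyclohexyl]-2-(triethylsilyloxy)acetate | CC(C)=CC[C@@H]1C[C@]([C@H](O[Si](CC)(CC)CC)C(=O)OC)(CC=C(C)C)C(=O)C(C(=O)C(C)C)C1(C)C
A6 | alternative 3 | 1-isobutyryl-2,2-dimethyl-3,5-diprenyl-6-(triethylsilyloxy)bicyclo[3.2.1]octane-7,8-dione | CC(C)=CC[C@@H]1C[C@]2(CC=C(C)C)C(=O)[C@@](C(=O)C(C)C)(C(=O)[C@H]2O[Si](CC)(CC)CC)C1(C)C
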